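Compound numbers are those of the steps and the compound list. Flavanone numbering is used throughout: unit 1 (rings A and C, unprimed atoms) carries the 4-methoxyphenyl group, and unit 2 (rings A' and C', primed atoms) carries the 4-hydroxyphenyl group.

## Analysis of the target

The target 21 is a biflavanone: two 5,7-dihydroxychroman-4-one units joined by the C3–C3' bond, with a 4-methoxyphenyl ring on C2 and a 4-hydroxyphenyl ring on C2'. The four stereocentres C2, C3, C3' and C2' are contiguous and have the configuration (2S,3R,2'S,3'S). Read from the structure, unit 1 is 2,3-trans and unit 2 is 2',3'-cis, so the molecule is unsymmetrical both in constitution (OMe against OH) and in relative configuration, and a dimerisation cannot make it. C3 and C3' are both α to a ketone, each ring C can open by retro-oxa-Michael reaction, and the cis unit is the less stable arrangement, so base or acid would move it towards trans. Five free phenols sit on oxidation-prone rings and must be told apart from the single methyl ether. The hard part is to set the disfavoured cis pair C2'/C3' with absolute control next to a pair that equilibrates freely, across a bond between two tertiary carbons. The strategy rests on ring C': the bonds O1'–C2' and C3'–C4' leave the aryl group on C2' and the substituent on C3' on the same face. This is the imprint of a suprafacial [4+2] addition of a ring-A' ortho-quinone methide (O1'=C8a'–C4a'=C4') to a (Z)-alkene. If C4' is kept as a methylene, C3' has no acidic hydrogen and the cis pair is inert while unit 1 is built.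

## Retrosynthetic reasoning

**21 to 20.** The five phenols are masked as benzyl ethers and freed by hydrogenolysis in the last step. Only then are the free phloroglucinol-type rings and the epimerisable cis ketone present together, and the conditions are neutral. The methyl ether is not affected, so the two kinds of aryl oxygen are told apart from the start.

**20 to 19 to 18.** The C4' ketone is taken back to a methylene group. With C4' as CH2 the cis pair C2'/C3' cannot epimerise, so all base-mediated chemistry can be done before this oxygen is introduced. The forward direction needs a benzylic oxidation that picks C4' among several benzylic positions (hydride abstraction at the most electron-rich site, giving 19), then a non-basic alcohol oxidation to 20.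

**18 to 15 and 16 through 17.** Ring C is opened at O1–C2 (retro-oxa-Michael to chalcone 17) and then at C2–C3 (retro-aldol to ketone 15 and aldehyde 16). C2 and C3 are cut because they are the two centres of the target that can equilibrate, so their trans relationship can be left to thermodynamics. The forward reaction must also choose between the two trans arrangements relative to the fixed C3' centre, and the neighbouring stereocentre is relied on for that.

**15 to 14 to 10 and 12 through 13.** The aryl–carbonyl bond C4–C4a is cut, giving the Weinreb amide 10 and an aryl nucleophile 13 made from bromide 12. The symmetrical tribenzyl ether 11 is chosen as the source of ring A because its bromination has only one possible outcome. The two ortho benzyl ethers of ketone 14 are equivalent, so chelation to the new ketone can release either one to give phenol 15.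

**10 to 9.** A functional-group change at the end of the two-carbon arm. The arm methylene becomes C3 and the ester carbon becomes C4.

**9 to 3 and 7 through 8 (key disconnection).** The bonds O1'–C2' and C3'–C4' are cut in a retro-hetero-Diels–Alder sense, giving the ortho-quinone methide 8 (from salicyl alcohol 3) and the (Z)-styrene 7. This is the only disconnection of ring C' in which both stereocentres come from one stereospecific event. The alkene geometry fixes cis, and a chiral Brønsted acid bound to 8 can fix the absolute sense. It also removes one ring, two skeletal bonds and two stereocentres at once and leads to two simple achiral pieces.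

**3 to 2 to 1.** The benzylic alcohol comes from the aldehyde 2 by hydride reduction. Compound 2 comes from the trihydroxy aldehyde 1 by twofold benzylation, which stops by itself at the hydrogen-bonded hydroxyl.

**7 to 6 to 4 and 5.** The (Z) geometry is taken from syn-semihydrogenation of the alkyne 6, not from an olefination. Ylides that carry a carboxylate give mainly (E)-alkenes with aromatic aldehydes, and a β,γ-unsaturated ester should not meet base. Alkyne 6 is cut between C2 and C3 of the butynoate into the terminal alkyne 4 and the diazo ester 5. The ethyl ester is used because 5 is the commercial diazo ester; the ester alkyl group is a spectator.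

## Alternatives that were turned down

**Alternative 1:** The cut is at C2–C3 of unit 1. The enol acetal A2, a 4-alkylidene-1,3-benzodioxine made from anisaldehyde, would be opened by Me2AlCl at the bond between the acetal carbon and the enol oxygen. The aluminium enolate would then close through carbon onto the aryloxy-stabilised cation to give the trans chromanone A1, whose silyloxyethyl chain supplies C3' and C4'.
- For: ring C forms under Lewis-acid control with a dependable trans outcome, the benzyl ethers tolerate the conditions, and A2 is easy to assemble.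
- Against: the acetal carbon becomes planar on ionisation, so the absolute configuration at C2 is not transferred and would need a chiral Lewis acid or a resolution. More seriously, only the easy, thermodynamic half of the molecule is solved. Ring C' would have to be built from the side chain next to a finished, base-labile flavanone, by chemistry that favours trans, so the cis pair has no controlling element.
- Comparison: A1 is at least as strong as the chosen route in forming unit 1, since it does not depend on a hindered condensation. The chosen route offers instead a stereospecific origin for the cis pair, catalyst control of absolute configuration, and construction of the fragile half while nothing else can be damaged.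

**Alternative 2:** The cuts are at both aryl–carbonyl bonds, C4–C4a and C4'–C4a'. The succinic acid A4 already carries the two aryl(aryloxy)methyl groups. As its bis(mixed anhydride) with trifluoroacetic anhydride it would acylate each 3,5-dibenzyloxyphenyl ether ortho to the ether oxygen, closing rings C and C' in one operation to give A3, which is the same compound as 20.
- For: the approach is convergent, the acylation has only one reachable and strongly activated position on each ring, and the end game is one hydrogenolysis with no C–H oxidation. On step economy after the key step it is stronger than the chosen route.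
- Against: all four contiguous stereocentres, including two benzylic aryl ether centres, must be set on an open chain beforehand, so the stereochemical problem is only moved. In the acidic anhydride medium the 4-alkoxybenzylic aryl ethers can ionise or be lost by β-elimination. Once ring C' is closed, its new ketone can enolise and let C3' go to trans.
- Comparison: the chosen route needs more steps after its key step, but it creates the cis pair in the bond-forming event that defines it and keeps C4' as a methylene until the neutral final steps.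

**Alternative 3:** The cut is at C2'–C3'. The diazoketone A6, attached by its diazo carbon to C3 of a finished unit 1, would be decomposed by Rh2(OAc)4. The rhodium carbene would insert into a benzylic C–H bond of one of two equivalent ortho 4-benzyloxybenzyl ethers to close ring C' and give A5, whose extra 4-benzyloxybenzyl group would be lost in the final hydrogenolysis.
- For: such insertions tend to give cis-2,3-disubstituted chromanones kinetically, C4' is already a ketone, and the target is one step away. Here it is stronger than the chosen route.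
- Against: the carbene carbon bears a secondary alkyl group with a β-hydrogen (H3), and 1,2-hydride migration to an enone is normally faster than insertion through a six-membered transition state. The electron-rich rings invite cyclopropanation. Diazo transfer would have to be done on a hindered ketone that already contains the base-labile unit 1. The facial selectivity at C3' relative to C3 rests on substrate bias.
- Comparison: the chosen route is longer after the key step, but its key step joins two simple achiral partners, takes the relative configuration from alkene geometry and the absolute configuration from a catalyst.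

Key step: step 5

**Assumptions.**
- The enantiomer of the phosphoric acid that gives the (2S,3S) chroman 9 is chosen by trial.
- Compounds 1, 4, 5, 11 and 16 are taken as commercially available.

## Route

**Step 1**
Reactants: 1 2,4,6-trihydroxybenzaldehyde
Product: 2 2,4-bis(benzyloxy)-6-hydroxybenzaldehyde
Conditions: BnBr (2.05 equiv), K2CO3 (2.2 equiv), DMF, 0 °C → rt
Reagents that add atoms: benzyl bromide, BrCc1ccccc1
Why: Williamson ether synthesis; the 4-hydroxyl and one 2-hydroxyl are alkylated, while the last hydroxyl is held in a strong hydrogen bond to the formyl oxygen and should resist a third alkylation, as acyl phloroglucinols do.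

**Step 2**
Reactants: 2 2,4-bis(benzyloxy)-6-hydroxybenzaldehyde
Product: 3 3,5-bis(benzyloxy)-2-(hydroxymethyl)phenol
Conditions: NaBH4, THF/MeOH, 0 °C; aq NH4Cl work-up near pH 7; used without storage
Reagents that add atoms: none
Why: Borohydride reduction of the aldehyde to the benzylic alcohol; the cold, non-acidic work-up matters because this electron-rich salicyl alcohol ionises easily, which is the property used in step 5.

**Step 3**
Reactants: 4 1-(benzyloxy)-4-ethynylbenzene; 5 ethyl diazoacetate
Product: 6 ethyl 4-[4-(benzyloxy)phenyl]but-3-ynoate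
Conditions: CuI (5 mol %), MeCN, rt
Reagents that add atoms: none
Why: Copper-catalysed coupling of a terminal alkyne with a diazoacetate gives the 3-alkynoate directly and without base, so the skipped ester should not isomerise to the allenoate.

**Step 4**
Reactants: 6 ethyl 4-[4-(benzyloxy)phenyl]but-3-ynoate
Product: 7 ethyl (3Z)-4-[4-(benzyloxy)phenyl]but-3-enoate
Conditions: H2 (1 atm), Pd/CaCO3–Pb(OAc)2 (Lindlar catalyst), quinoline, EtOAc, rt, stopped after 1 equiv H2
Reagents that add atoms: none
Why: Lindlar syn-semihydrogenation delivers both hydrogens to one face of the alkyne and fixes the (Z) geometry; the poisoned catalyst leaves the benzyl ether intact and the neutral medium keeps the β,γ-unsaturated ester out of conjugation.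

**Step 5**
Reactants: 3 3,5-bis(benzyloxy)-2-(hydroxymethyl)phenol; 7 ethyl (3Z)-4-[4-(benzyloxy)phenyl]but-3-enoate
Product: 9 ethyl 2-[(2S,3S)-5,7-bis(benzyloxy)-2-[4-(benzyloxy)phenyl]-3,4-dihydro-2H-chromen-3-yl]acetate (2,3-cis), via ortho-quinone methide 8 (not isolated)
Conditions: the appropriate enantiomer of 3,3'-bis(2,4,6-triisopropylphenyl)-1,1'-binaphthyl-2,2'-diyl hydrogen phosphate (10 mol %), 7 (2 equiv), 4 Å MS, toluene, −20 → 0 °C, 3 added slowly
Reagents that add atoms: none
Why: The phosphoric acid protonates the benzylic hydroxyl of 3 and loss of water gives the ortho-quinone methide 8, which stays hydrogen-bonded through its carbonyl oxygen to the chiral phosphate. The electron-rich (Z)-styrene 7 then adds across the O=C–C=CH2 unit of 8 in an inverse-demand hetero-Diels–Alder reaction; the closest known reaction type is the chiral Brønsted-acid-catalysed [4+2] addition of ortho-quinone methides from 2-(hydroxymethyl)phenols to styrenes, which gives 2-arylchromans. Ring C' is closed by this [4+2] cycloaddition, with O1', C8a', C4a' and C4' coming from 8 and C2' and C3' from 7, and with C3'–C4' formed ahead of O1'–C2' in an asynchronous transition state. The regiochemistry follows from polarisation: the methide carbon bonds to the alkene carbon that bears the ester arm, so positive charge builds up on the carbon carrying the 4-benzyloxyphenyl group, where the oxygen terminus then bonds. The relative configuration of C2' and C3' is copied from the alkene, because both bonds form on one face of the (Z) double bond and the aryl group and the acetate arm therefore end up cis whether the approach is endo or exo. The absolute configuration of both centres is set together by the chiral phosphate, whose 2,4,6-triisopropylphenyl groups leave one enantioface of the alkene open to the bound quinone methide. The step needs retention of geometry, enantioface selection and chemoselectivity over Friedel–Crafts self-condensation; the tight pairing of the phosphate-bound phenoxide with the developing benzylic cation in a non-polar solvent at low temperature should make ring closure faster than rotation about C2'–C3', and slow addition of 3 to excess 7 keeps the concentration of 8 low.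

**Step 6**
Reactants: 9 ethyl 2-[(2S,3S)-5,7-bis(benzyloxy)-2-[4-(benzyloxy)phenyl]-3,4-dihydro-2H-chromen-3-yl]acetate
Product: 10 2-[(2S,3S)-5,7-bis(benzyloxy)-2-[4-(benzyloxy)phenyl]-3,4-dihydro-2H-chromen-3-yl]-N-methoxy-N-methylacetamide
Conditions: MeNH(OMe)·HCl, i-PrMgCl, THF, −20 → 0 °C
Reagents that add atoms: N,O-dimethylhydroxylamine hydrochloride, CNOC.Cl
Why: Direct aminolysis of the ester by the chloromagnesium amide of N,O-dimethylhydroxylamine (Weinreb amide synthesis); neither stereocentre is α to the carbonyl group, so the basic conditions cannot epimerise them.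

**Step 7**
Reactants: 11 1,3,5-tris(benzyloxy)benzene
Product: 12 1,3,5-tris(benzyloxy)-2-bromobenzene
Conditions: NBS (1.0 equiv), CH2Cl2, −20 → 0 °C
Reagents that add atoms: N-bromosuccinimide, O=C1CCC(=O)N1Br
Why: Electrophilic aromatic bromination; the three free ring positions are equivalent, so there is no regiochemical question, and one equivalent of reagent at low temperature should hold the reaction at the monobromide.

**Step 8**
Reactants: 12 1,3,5-tris(benzyloxy)-2-bromobenzene; 10 2-[(2S,3S)-5,7-bis(benzyloxy)-2-[4-(benzyloxy)phenyl]-3,4-dihydro-2H-chromen-3-yl]-N-methoxy-N-methylacetamide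
Product: 14 2-[(2S,3S)-5,7-bis(benzyloxy)-2-[4-(benzyloxy)phenyl]-3,4-dihydro-2H-chromen-3-yl]-1-[2,4,6-tris(benzyloxy)phenyl]ethan-1-one, via aryllithium 13 (not isolated)
Conditions: 12 (1.6 equiv), n-BuLi (1.5 equiv), THF, −78 °C; then 10, −78 → −20 °C; aq NH4Cl
Reagents that add atoms: none
Why: Bromine–lithium exchange followed by Weinreb ketone synthesis; the chelated tetrahedral intermediate survives until the quench and prevents a second addition, and the excess of the hindered aryllithium offsets any enolisation of the amide.

**Step 9**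
Reactants: 14 2-[(2S,3S)-5,7-bis(benzyloxy)-2-[4-(benzyloxy)phenyl]-3,4-dihydro-2H-chromen-3-yl]-1-[2,4,6-tris(benzyloxy)phenyl]ethan-1-one
Product: 15 1-[2,4-bis(benzyloxy)-6-hydroxyphenyl]-2-[(2S,3S)-5,7-bis(benzyloxy)-2-[4-(benzyloxy)phenyl]-3,4-dihydro-2H-chromen-3-yl]ethan-1-one
Conditions: MgBr2·OEt2 (3 equiv), toluene/Et2O, rt → 45 °C; 1 M HCl work-up
Reagents that add atoms: none
Why: Chelation-controlled ortho-debenzylation: magnesium binds the ketone oxygen and a neighbouring benzyloxy oxygen, and bromide removes that benzyl group by SN2 attack. The two ortho ethers are equivalent, the magnesium phenoxide chelate formed after the first cleavage should shut down the second, and the five other benzyl ethers have no carbonyl neighbour.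

**Step 10**
Reactants: 15 1-[2,4-bis(benzyloxy)-6-hydroxyphenyl]-2-[(2S,3S)-5,7-bis(benzyloxy)-2-[4-(benzyloxy)phenyl]-3,4-dihydro-2H-chromen-3-yl]ethan-1-one; 16 4-methoxybenzaldehyde
Product: 18 (2S,3R)-5,7-bis(benzyloxy)-3-[(2S,3S)-5,7-bis(benzyloxy)-2-[4-(benzyloxy)phenyl]-3,4-dihydro-2H-chromen-3-yl]-2-(4-methoxyphenyl)-2,3-dihydro-4H-chromen-4-one, via chalcone 17 (not isolated)
Conditions: pyrrolidine (1.2 equiv), EtOH/toluene, 70 °C
Reagents that add atoms: none
Why: Amine-mediated Claisen–Schmidt-type aldol condensation (through the iminium ion of 16) gives chalcone 17, and the phenoxide closes ring C by 6-endo-trig oxa-Michael addition. Both events are reversible, so C2 and C3 should settle under thermodynamic control in the diequatorial 2,3-trans arrangement; of the two trans forms the (2S,3R) one is expected to prevail, because with H3 and H3' anti it places the two aryl-bearing carbons C2 and C2' anti about the C3–C3' bond. C2' and C3' have no acidic hydrogen at this stage and are not touched.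

**Step 11**
Reactants: 18 (2S,3R)-5,7-bis(benzyloxy)-3-[(2S,3S)-5,7-bis(benzyloxy)-2-[4-(benzyloxy)phenyl]-3,4-dihydro-2H-chromen-3-yl]-2-(4-methoxyphenyl)-2,3-dihydro-4H-chromen-4-one
Product: 19 the C4'-hydroxy derivative of 18, (2S,3R)-5,7-bis(benzyloxy)-3-[(2S,3R,4RS)-5,7-bis(benzyloxy)-2-[4-(benzyloxy)phenyl]-4-hydroxy-3,4-dihydro-2H-chromen-3-yl]-2-(4-methoxyphenyl)-2,3-dihydro-4H-chromen-4-one (C4' epimers; C2, C3, C2' and C3' arranged in space as in 18)
Conditions: DDQ (1.3 equiv), CH2Cl2/H2O (10:1), 0 °C → rt
Reagents that add atoms: water, O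
Why: Hydride abstraction by the quinone at C4', the only benzylic methylene, whose cation is stabilised by O1' and the 5'- and 7'-benzyloxy groups, followed by capture with water; this is the benzylic C4 oxidation known for protected flavan-3-ols. The C2–H bond of unit 1 should be far less hydridic because O1 is tied up as a vinylogous ester with the C4 ketone, and the configuration of the new carbinol centre does not matter.

**Step 12**
Reactants: 19 the C4'-hydroxy derivative of 18
Product: 20 (2S,3R)-5,7-bis(benzyloxy)-3-[(2S,3S)-5,7-bis(benzyloxy)-2-[4-(benzyloxy)phenyl]-4-oxo-3,4-dihydro-2H-chromen-3-yl]-2-(4-methoxyphenyl)-2,3-dihydro-4H-chromen-4-one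
Conditions: Dess–Martin periodinane, pyridine, CH2Cl2, 0 °C → rt
Reagents that add atoms: none
Why: Dess–Martin oxidation of the secondary benzylic alcohol under buffered, non-basic conditions, so that C3', which becomes α to a ketone in this step, keeps its cis relationship to C2'.

**Step 13**
Reactants: 20 (2S,3R)-5,7-bis(benzyloxy)-3-[(2S,3S)-5,7-bis(benzyloxy)-2-[4-(benzyloxy)phenyl]-4-oxo-3,4-dihydro-2H-chromen-3-yl]-2-(4-methoxyphenyl)-2,3-dihydro-4H-chromen-4-one
Product: 21 (2S,3R)-5,7-dihydroxy-3-[(2S,3S)-5,7-dihydroxy-2-(4-hydroxyphenyl)-4-oxo-3,4-dihydro-2H-chromen-3-yl]-2-(4-methoxyphenyl)-2,3-dihydro-4H-chromen-4-one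
Conditions: H2 (1 atm), Pd/C (10 %), EtOAc/MeOH, rt
Reagents that add atoms: none
Why: Catalytic hydrogenolysis should remove the five benzyl ethers under neutral conditions and leave the methyl ether, both aryl ketones and both ring ether bonds intact, as in standard flavanone deprotections; no acid or base meets the epimerisable cis unit.

## Compound list

1 | 2,4,6-trihydroxybenzaldehyde | O=Cc1c(O)cc(O)cc1O | starting material
2 | 2,4-bis(benzyloxy)-6-hydroxybenzaldehyde | O=Cc1c(O)cc(OCc2ccccc2)cc1OCc1ccccc1 | intermediate
3 | 3,5-bis(benzyloxy)-2-(hydroxymethyl)phenol | OCc1c(O)cc(OCc2ccccc2)cc1OCc1ccccc1 | intermediate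
4 | 1-(benzyloxy)-4-ethynylbenzene | C#Cc1ccc(OCc2ccccc2)cc1 | starting material
5 | ethyl diazoacetate | CCOC(=O)C=[N+]=[N-] | starting material
6 | ethyl 4-[4-(benzyloxy)phenyl]but-3-ynoate | CCOC(=O)CC#Cc1ccc(OCc2ccccc2)cc1 | intermediate
7 | ethyl (3Z)-4-[4-(benzyloxy)phenyl]but-3-enoate | CCOC(=O)C/C=C\c1ccc(OCc2ccccc2)cc1 | intermediate
8 | 3,5-bis(benzyloxy)-6-methylidenecyclohexa-2,4-dien-1-one (ortho-quinone methide, not isolated) | C=C1C(=O)C=C(OCc2ccccc2)C=C1OCc1ccccc1 | intermediate
9 | ethyl 2-[(2S,3S)-5,7-bis(benzyloxy)-2-[4-(benzyloxy)phenyl]-3,4-dihydro-2H-chromen-3-yl]acetate | CCOC(=O)C[C@@H]1Cc2c(OCc3ccccc3)cc(OCc3ccccc3)cc2O[C@@H]1c1ccc(OCc2ccccc2)cc1 | intermediate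
10 | 2-[(2S,3S)-5,7-bis(benzyloxy)-2-[4-(benzyloxy)phenyl]-3,4-dihydro-2H-chromen-3-yl]-N-methoxy-N-methylacetamide | CON(C)C(=O)C[C@@H]1Cc2c(OCc3ccccc3)cc(OCc3ccccc3)cc2O[C@@H]1c1ccc(OCc2ccccc2)cc1 | intermediate
11 | 1,3,5-tris(benzyloxy)benzene | c1c(OCc2ccccc2)cc(OCc2ccccc2)cc1OCc1ccccc1 | starting material
12 | 1,3,5-tris(benzyloxy)-2-bromobenzene | Brc1c(OCc2ccccc2)cc(OCc2ccccc2)cc1OCc1ccccc1 | intermediate
13 | [2,4,6-tris(benzyloxy)phenyl]lithium (not isolated) | [Li]c1c(OCc2ccccc2)cc(OCc2ccccc2)cc1OCc1ccccc1 | intermediate
14 | 2-[(2S,3S)-5,7-bis(benzyloxy)-2-[4-(benzyloxy)phenyl]-3,4-dihydro-2H-chromen-3-yl]-1-[2,4,6-tris(benzyloxy)phenyl]ethan-1-one | O=C(C[C@@H]1Cc2c(OCc3ccccc3)cc(OCc3ccccc3)cc2O[C@@H]1c1ccc(OCc2ccccc2)cc1)c1c(OCc2ccccc2)cc(OCc2ccccc2)cc1OCc1ccccc1 | intermediate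
15 | 1-[2,4-bis(benzyloxy)-6-hydroxyphenyl]-2-[(2S,3S)-5,7-bis(benzyloxy)-2-[4-(benzyloxy)phenyl]-3,4-dihydro-2H-chromen-3-yl]ethan-1-one | O=C(C[C@@H]1Cc2c(OCc3ccccc3)cc(OCc3ccccc3)cc2O[C@@H]1c1ccc(OCc2ccccc2)cc1)c1c(O)cc(OCc2ccccc2)cc1OCc1ccccc1 | intermediate
16 | 4-methoxybenzaldehyde | COc1ccc(C=O)cc1 | starting material
17 | (2E)-1-[2,4-bis(benzyloxy)-6-hydroxyphenyl]-2-[(2S,3S)-5,7-bis(benzyloxy)-2-[4-(benzyloxy)phenyl]-3,4-dihydro-2H-chromen-3-yl]-3-(4-methoxyphenyl)prop-2-en-1-one (chalcone, not isolated) | COc1ccc(/C=C(\[C@@H]2Cc3c(OCc4ccccc4)cc(OCc4ccccc4)cc3O[C@@H]2c2ccc(OCc3ccccc3)cc2)C(=O)c2c(O)cc(OCc3ccccc3)cc2OCc2ccccc2)cc1 | intermediate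
18 | (2S,3R)-5,7-bis(benzyloxy)-3-[(2S,3S)-5,7-bis(benzyloxy)-2-[4-(benzyloxy)phenyl]-3,4-dihydro-2H-chromen-3-yl]-2-(4-methoxyphenyl)-2,3-dihydro-4H-chromen-4-one | COc1ccc([C@H]2Oc3cc(OCc4ccccc4)cc(OCc4ccccc4)c3C(=O)[C@@H]2[C@@H]2Cc3c(OCc4ccccc4)cc(OCc4ccccc4)cc3O[C@@H]2c2ccc(OCc3ccccc3)cc2)cc1 | intermediate
19 | C4'-hydroxy derivative of 18, (2S,3R)-5,7-bis(benzyloxy)-3-[(2S,3R,4RS)-5,7-bis(benzyloxy)-2-[4-(benzyloxy)phenyl]-4-hydroxy-3,4-dihydro-2H-chromen-3-yl]-2-(4-methoxyphenyl)-2,3-dihydro-4H-chromen-4-one (C4' epimers) | COc1ccc([C@H]2Oc3cc(OCc4ccccc4)cc(OCc4ccccc4)c3C(=O)[C@@H]2[C@@H]2C(O)c3c(OCc4ccccc4)cc(OCc4ccccc4)cc3O[C@@H]2c2ccc(OCc3ccccc3)cc2)cc1 | intermediate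
20 | (2S,3R)-5,7-bis(benzyloxy)-3-[(2S,3S)-5,7-bis(benzyloxy)-2-[4-(benzyloxy)phenyl]-4-oxo-3,4-dihydro-2H-chromen-3-yl]-2-(4-methoxyphenyl)-2,3-dihydro-4H-chromen-4-one | COc1ccc([C@H]2Oc3cc(OCc4ccccc4)cc(OCc4ccccc4)c3C(=O)[C@@H]2[C@@H]2C(=O)c3c(OCc4ccccc4)cc(OCc4ccccc4)cc3O[C@@H]2c2ccc(OCc3ccccc3)cc2)cc1 | intermediate
21 | (2S,3R)-5,7-dihydroxy-3-[(2S,3S)-5,7-dihydroxy-2-(4-hydroxyphenyl)-4-oxo-3,4-dihydro-2H-chromen-3-yl]-2-(4-methoxyphenyl)-2,3-dihydro-4H-chromen-4-one | COc1ccc([C@H]2Oc3cc(O)cc(O)c3C(=O)[C@@H]2[C@@H]2C(=O)c3c(O)cc(O)cc3O[C@@H]2c2ccc(O)cc2)cc1 | target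

## Step count and least certain steps

Total: 13 steps. Longest linear sequence: 10 steps (1 → 2 → 3 → 9 → 10 → 14 → 15 → 18 → 19 → 20 → 21; steps 1, 2, 5, 6, 8, 9, 10, 11, 12 and 13).

**Step 5 (key step).**
- Risks: the cycloaddition may become stepwise, so that rotation in a longer-lived benzylic cation erodes the cis geometry or the ester carbonyl captures the cation. Enantioface discrimination may be weak, because the catalyst is bound only to the quinone methide. The electron-rich arenes may consume the quinone methide by Friedel–Crafts self-condensation.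
- Fallback: it sets out from 3 and 7 and returns at 9. Compound 3 is heated with excess 7 in toluene at about 150 °C in a sealed vessel without acid. Thermal loss of water gives 8, which should add in a concerted, geometry-retaining hetero-Diels–Alder reaction to give racemic ethyl 2-[cis-5,7-bis(benzyloxy)-2-[4-(benzyloxy)phenyl]-3,4-dihydro-2H-chromen-3-yl]acetate F1. Preparative chromatography on a chiral stationary phase then provides 9.

**Step 10.**
- Risks: condensation at the hindered α-methylene of a 2,6-disubstituted aryl ketone may be slow, and the equilibrium preference between the two trans arrangements relative to C3' may be small.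
- Fallback: it sets out from 15 and 16 and returns at 18. Ketone 15 is deprotonated twice with LiN(SiMe3)2 in THF at −78 °C to the dilithium phenoxide enolate of 15 F2. Addition of 16 gives 1-[2,4-bis(benzyloxy)-6-hydroxyphenyl]-2-[(2S,3S)-5,7-bis(benzyloxy)-2-[4-(benzyloxy)phenyl]-3,4-dihydro-2H-chromen-3-yl]-3-hydroxy-3-(4-methoxyphenyl)propan-1-one F3 in a kinetically controlled aldol reaction. Mitsunobu cyclisation (PPh3, diisopropyl azodicarboxylate) closes O1–C2 by displacement of the benzylic hydroxyl, and a catalytic amount of DBU then equilibrates C3 to the trans flavanone 18. If separation is needed, the minor fraction can be returned to the equilibrating conditions of step 10.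

**Step 9.**
- Risks: more than one benzyl ether may be lost, or the Lewis acid may open the 4-alkoxybenzylic O1'–C2' bond, which would erase the cis relationship.
- Fallback: it sets out from 10 and returns at 15, and it introduces ring A with the phenol already differentiated. Commercial 3,5-bis(benzyloxy)phenol F4 is brominated ortho to the hydroxyl (NBS, catalytic i-Pr2NH, CH2Cl2) to 2-bromo-3,5-bis(benzyloxy)phenol F5. This is protected with chloromethyl methyl ether and i-Pr2NEt as 1,5-bis(benzyloxy)-2-bromo-3-(methoxymethoxy)benzene F6. Bromine–lithium exchange gives [2,4-bis(benzyloxy)-6-(methoxymethoxy)phenyl]lithium F7, which adds to 10 to give 1-[2,4-bis(benzyloxy)-6-(methoxymethoxy)phenyl]-2-[(2S,3S)-5,7-bis(benzyloxy)-2-[4-(benzyloxy)phenyl]-3,4-dihydro-2H-chromen-3-yl]ethan-1-one F8. Dilute HCl in MeOH/THF at rt removes the acetal and gives 15.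

**Step 11.**
- Risks: the C4' cation may lose the C3' proton to give a chromene instead of being trapped by water, which would destroy the C3' stereocentre. Hydride abstraction may also occur at C2, the other alkoxybenzylic ether position.
- Fallback: it sets out from 18 and returns at 19. Benzylic acetoxylation with Pb(OAc)4 in toluene at rt, a reaction known for 5,7-dialkoxyflavans, delivers acetate within the metal-bound intermediate and should give the C4'-acetoxy derivative of 18 F9. Hydrolysis with K2CO3 in aqueous MeOH/THF then gives 19.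

## Further compounds

F1 | step 5 | racemic ethyl 2-[cis-5,7-bis(benzyloxy)-2-[4-(benzyloxy)phenyl]-3,4-dihydro-2H-chromen-3-yl]acetate, (2S,3S) and (2R,3R) | CCOC(=O)C[C@@H]1Cc2c(OCc3ccccc3)cc(OCc3ccccc3)cc2O[C@@H]1c1ccc(OCc2ccccc2)cc1.CCOC(=O)C[C@H]1Cc2c(OCc3ccccc3)cc(OCc3ccccc3)cc2O[C@H]1c1ccc(OCc2ccccc2)cc1
F2 | step 10 | dilithium phenoxide enolate of 15 | [Li+].[Li+].[O-]C(=C[C@@H]1Cc2c(OCc3ccccc3)cc(OCc3ccccc3)cc2O[C@@H]1c1ccc(OCc2ccccc2)cc1)c1c([O-])cc(OCc2ccccc2)cc1OCc1ccccc1
F3 | step 10 | 1-[2,4-bis(benzyloxy)-6-hydroxyphenyl]-2-[(2S,3S)-5,7-bis(benzyloxy)-2-[4-(benzyloxy)phenyl]-3,4-dihydro-2H-chromen-3-yl]-3-hydroxy-3-(4-methoxyphenyl)propan-1-one (diastereomers at the two new centres) | COc1ccc(C(O)C([C@@H]2Cc3c(OCc4ccccc4)cc(OCc4ccccc4)cc3O[C@@H]2c2ccc(OCc3ccccc3)cc2)C(=O)c2c(O)cc(OCc3ccccc3)cc2OCc2ccccc2)cc1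
F4 | step 9 | 3,5-bis(benzyloxy)phenol | Oc1cc(OCc2ccccc2)cc(OCc2ccccc2)c1
F5 | step 9 | 2-bromo-3,5-bis(benzyloxy)phenol | Oc1cc(OCc2ccccc2)cc(OCc2ccccc2)c1Br
F6 | step 9 | 1,5-bis(benzyloxy)-2-bromo-3-(methoxymethoxy)benzene | COCOc1cc(OCc2ccccc2)cc(OCc2ccccc2)c1Br
F7 | step 9 | [2,4-bis(benzyloxy)-6-(methoxymethoxy)phenyl]lithium | [Li]c1c(OCOC)cc(OCc2ccccc2)cc1OCc1ccccc1
F8 | step 9 | 1-[2,4-bis(benzyloxy)-6-(methoxymethoxy)phenyl]-2-[(2S,3S)-5,7-bis(benzyloxy)-2-[4-(benzyloxy)phenyl]-3,4-dihydro-2H-chromen-3-yl]ethan-1-one | O=C(C[C@@H]1Cc2c(OCc3ccccc3)cc(OCc3ccccc3)cc2O[C@@H]1c1ccc(OCc2ccccc2)cc1)c1c(OCOC)cc(OCc2ccccc2)cc1OCc1ccccc1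
F9 | step 11 | C4'-acetoxy derivative of 18, (2S,3S,4RS)-5,7-bis(benzyloxy)-3-[(2S,3R)-5,7-bis(benzyloxy)-2-(4-methoxyphenyl)-4-oxo-3,4-dihydro-2H-chromen-3-yl]-2-[4-(benzyloxy)phenyl]-3,4-dihydro-2H-chromen-4-yl acetate (C4' epimers) | COc1ccc([C@H]2Oc3cc(OCc4ccccc4)cc(OCc4ccccc4)c3C(=O)[C@@H]2[C@@H]2C(OC(C)=O)c3c(OCc4ccccc4)cc(OCc4ccccc4)cc3O[C@@H]2c2ccc(OCc3ccccc3)cc2)cc1
A1 | alternative 1 | trans-5,7-bis(benzyloxy)-2-(4-methoxyphenyl)-3-[2-(triisopropylsilyloxy)ethyl]chroman-4-one | COc1ccc([C@H]2Oc3cc(OCc4ccccc4)cc(OCc4ccccc4)c3C(=O)[C@@H]2CCO[Si](C(C)C)(C(C)C)C(C)C)cc1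
A2 | alternative 1 | 5,7-bis(benzyloxy)-2-(4-methoxyphenyl)-4-[3-(triisopropylsilyloxy)propylidene]-4H-1,3-benzodioxine (racemic at the acetal carbon, alkene geometry not fixed) | COc1ccc(C2Oc3cc(OCc4ccccc4)cc(OCc4ccccc4)c3C(=CCCO[Si](C(C)C)(C(C)C)C(C)C)O2)cc1
A3 | alternative 2 | penta-O-benzyl target, identical with 20 | COc1ccc([C@H]2Oc3cc(OCc4ccccc4)cc(OCc4ccccc4)c3C(=O)[C@@H]2[C@@H]2C(=O)c3c(OCc4ccccc4)cc(OCc4ccccc4)cc3O[C@@H]2c2ccc(OCc3ccccc3)cc2)cc1
A4 | alternative 2 | 2-{[3,5-bis(benzyloxy)phenoxy](4-methoxyphenyl)methyl}-3-{[3,5-bis(benzyloxy)phenoxy][4-(benzyloxy)phenyl]methyl}butanedioic acid, the four centres arranged as C2, C3, C3' and C2' of 20 | COc1ccc([C@@H](Oc2cc(OCc3ccccc3)cc(OCc3ccccc3)c2)[C@H](C(=O)O)[C@H](C(=O)O)[C@H](Oc2cc(OCc3ccccc3)cc(OCc3ccccc3)c2)c2ccc(OCc3ccccc3)cc2)cc1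
A5 | alternative 3 | protected target with a 4-benzyloxybenzyl ether on the C5' oxygen | COc1ccc([C@H]2Oc3cc(OCc4ccccc4)cc(OCc4ccccc4)c3C(=O)[C@@H]2[C@@H]2C(=O)c3c(OCc4ccc(OCc5ccccc5)cc4)cc(OCc4ccccc4)cc3O[C@@H]2c2ccc(OCc3ccccc3)cc2)cc1
A6 | alternative 3 | 1-[4-(benzyloxy)-2,6-bis(4-benzyloxybenzyloxy)phenyl]-2-diazo-2-[trans-5,7-bis(benzyloxy)-2-(4-methoxyphenyl)-4-oxo-3,4-dihydro-2H-chromen-3-yl]ethan-1-one | COc1ccc([C@H]2Oc3cc(OCc4ccccc4)cc(OCc4ccccc4)c3C(=O)[C@@H]2C(=[N+]=[N-])C(=O)c2c(OCc3ccc(OCc4ccccc4)cc3)cc(OCc3ccccc3)cc2OCc2ccc(OCc3ccccc3)cc2)cc1
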